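**Plan**

- Ring numbering: O1, O2, C3 (bears CH2CO2Me), C4, C5, C6 (bears OMe and the side chain). C4 and C5 are the only ring atoms of the 1,2-dioxane without a heteroatom, so once C3 and C6 are tied together through O2–O1 the ring can be closed between them.
- Retrosynthetic cuts, in order: the terminal alkyne carbon (Ohira–Bestmann), the C(sp)–C(sp2) bond of the enyne (Sonogashira), ring bond C4–C5 (ring-closing metathesis, then saturation), the C6–O1 ketal bond (hydroperoxide added to a 1-methoxyallene), the C3–O2 bond (asymmetric β-peroxidation of sorbaldehyde).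
- Forward: hydroperoxide 7 and methoxyallene 14 give mixed peroxyketal 15; metathesis closes the only ring (16); diimide, acid–methanol equilibration and desilylation give alkyne 19; coupling with iodoalkenal 23 and alkyne homologation finish the chain.
- Stereochemistry: C3 comes from the amine-catalysed peroxidation (3R in the open chain becomes 3S in the saturated ring only through a CIP priority change). C6 is set by equilibration to the anomerically favoured 3,6-cis isomer. The E-alkene comes from hydrozirconation–iodination.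

Key step: step 9

Assumption: the hydroperoxide enters the iminium ion of 3 on the face remote from the diaryl(silyloxy)methyl arm, as other heteroatom nucleophiles do with this catalyst class; on that model the (R)-catalyst gives 3R.

**Route**

Step 1
Reactants: 1 2,3-dimethylbut-2-ene
Product: 2 2-hydroperoxy-2-methoxypropane
Conditions: O3, MeOH/CH2Cl2, −78 °C; Ar purge; kept and used as a solution
Reagents that add atoms: ozone, [O-][O+]=O; methanol, CO
Why: Criegee ozonolysis in a participating solvent splits the symmetrical alkene into acetone and acetone O-oxide, and methanol traps the carbonyl oxide as the α-methoxy hydroperoxide.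

Step 2
Reactants: 3 (2E,4E)-hexa-2,4-dienal; 2 2-hydroperoxy-2-methoxypropane
Product: 4 (3R,4E)-3-[(2-methoxypropan-2-yl)peroxy]hex-4-enal
Conditions: (R)-2-{bis[3,5-bis(trifluoromethyl)phenyl][(trimethylsilyl)oxy]methyl}pyrrolidine (10 mol%), PhCO2H (10 mol%), toluene, 0 °C; short silica plug, used at once
Reagents that add atoms: none
Why: Iminium-catalysed asymmetric conjugate addition of a hydroperoxide to an enal (β-peroxidation) should place the peroxide at C3 of the s-trans E-iminium ion, the carbon also attacked in amine-catalysed epoxidation of 2,4-dienals, on the face left open by the diaryl(silyloxy)methyl arm to set 3R, while the acid co-catalyst protonates the enamine before it can close to an epoxide.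

Step 3
Reactants: 4 (3R,4E)-3-[(2-methoxypropan-2-yl)peroxy]hex-4-enal
Product: 5 (3R,4E)-3-[(2-methoxypropan-2-yl)peroxy]hex-4-enoic acid
Conditions: NaClO2, NaH2PO4, 2-methylbut-2-ene, t-BuOH/H2O, 0 °C
Reagents that add atoms: sodium chlorite, [Na+].[O-]Cl=O
Why: Pinnick oxidation takes the aldehyde to the acid under buffered, non-basic conditions that spare the O–O bond, the alkene (HOCl is scavenged) and the base-sensitive β-peroxy stereocentre, and any partial loss of the ketal is harmless because step 4 removes it.

Step 4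
Reactants: 5 (3R,4E)-3-[(2-methoxypropan-2-yl)peroxy]hex-4-enoic acid
Product: 7 methyl (3R,4E)-3-hydroperoxyhex-4-enoate, via peroxyketal methyl ester 6 (not isolated)
Conditions: TMSCHN2 (1.1 equiv), PhMe/MeOH, 0 °C; then PPTS (20 mol%), MeOH, rt
Reagents that add atoms: (trimethylsilyl)diazomethane, C[Si](C)(C)C=[N+]=[N-]
Why: Methylation with (trimethylsilyl)diazomethane is neutral, and PPTS-catalysed transketalisation to methanol then frees the hydroperoxide from the 2-methoxyprop-2-yl peroxyketal without touching the allylic C3–O bond.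

Step 5
Reactants: 8 5-chloropent-1-yne
Product: 10 (5-chloropent-1-yn-1-yl)tri(propan-2-yl)silane, via lithium acetylide 9 (not isolated)
Conditions: n-BuLi, THF, −78 °C; TIPSCl, −78 °C → rt
Reagents that add atoms: chlorotri(propan-2-yl)silane, CC(C)[Si](Cl)(C(C)C)C(C)C
Why: Deprotonation of the terminal alkyne and C-silylation of the acetylide is standard, and the primary chloride is inert to the acetylide in THF without a dipolar co-solvent.

Step 6
Reactants: 10 (5-chloropent-1-yn-1-yl)tri(propan-2-yl)silane
Product: 11 (5-iodopent-1-yn-1-yl)tri(propan-2-yl)silane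
Conditions: NaI, acetone, reflux
Reagents that add atoms: sodium iodide, [Na+].[I-]
Why: Finkelstein exchange, driven by precipitation of NaCl, supplies the iodide needed for a clean alkylation in step 7.

Step 7
Reactants: 12 methoxyallene (1-methoxypropa-1,2-diene); 11 (5-iodopent-1-yn-1-yl)tri(propan-2-yl)silane
Product: 14 (6-methoxyocta-6,7-dien-1-yn-1-yl)tri(propan-2-yl)silane, via 1-lithio-1-methoxyallene 13 (not isolated)
Conditions: n-BuLi, THF, −40 °C; then 11, −78 °C → rt; chromatography on Et3N-deactivated silica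
Reagents that add atoms: none
Why: Methoxyallene is lithiated at C1 (α to oxygen) and this acryloyl-anion equivalent is alkylated by primary iodides at the same carbon to give 1-alkyl-1-methoxyallenes.

Step 8
Reactants: 7 methyl (3R,4E)-3-hydroperoxyhex-4-enoate; 14 (6-methoxyocta-6,7-dien-1-yn-1-yl)tri(propan-2-yl)silane
Product: 15 methyl (3R,4E)-3-({3-methoxy-8-[tri(propan-2-yl)silyl]oct-1-en-7-yn-3-yl}peroxy)hex-4-enoate (both ketal epimers)
Conditions: PPTS (5 mol%), CH2Cl2, 4 Å MS, −20 → 0 °C; Et3N quench
Reagents that add atoms: none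
Why: Acid-catalysed O–H addition to an alkoxyallene, the allene counterpart of hydroperoxide perketalisation with enol ethers, should protonate the central allene carbon and capture the 1-methoxyallyl cation at its oxygen-bearing carbon, giving the vinyl-substituted mixed peroxyketal irreversibly and without release of methanol (the uncontrolled ketal centre is corrected in step 11).

Step 9
Reactants: 15 methyl (3R,4E)-3-({3-methoxy-8-[tri(propan-2-yl)silyl]oct-1-en-7-yn-3-yl}peroxy)hex-4-enoate
Product: 16 methyl 2-[(3R)-6-methoxy-6-{5-[tri(propan-2-yl)silyl]pent-4-yn-1-yl}-3,6-dihydro-1,2-dioxin-3-yl]acetate (both C6 epimers)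
Conditions: Hoveyda–Grubbs second-generation catalyst (10 mol%), CH2Cl2 (5 mM), 40 °C, Ar sparge
Reagents that add atoms: none
Why: Ring-closing olefin metathesis: the ruthenium alkylidene loads on one alkene terminus (most likely the less hindered propenyl group), and [2+2] cycloaddition with the other alkene followed by cycloreversion joins C4 to C5 with loss of propene. The closest known reactions are the ring-closing metathesis of bis-allylic dialkyl peroxides to 3,6-dihydro-1,2-dioxines and of vinyl-substituted mixed acetals to 2-alkoxy-dihydropyrans. The six-membered ring closes by diene metathesis between two alkenyl groups held 1,4 to each other across the O–O tether, which can only deliver the cis ring alkene. No stereocentre is formed: C3 is not involved and both C6 epimers should cyclise. The step needs diene metathesis to win over enyne metathesis and the O–O bond to survive; the triisopropylsilyl cap keeps the alkyne out of the carbene manifold, the quaternary C6 favours the folded conformer, and dialkyl peroxides tolerate ruthenium carbenes at 40 °C.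

Step 10
Reactants: 16 methyl 2-[(3R)-6-methoxy-6-{5-[tri(propan-2-yl)silyl]pent-4-yn-1-yl}-3,6-dihydro-1,2-dioxin-3-yl]acetate
Product: 17 methyl 2-[(3S)-6-methoxy-6-{5-[tri(propan-2-yl)silyl]pent-4-yn-1-yl}-1,2-dioxan-3-yl]acetate (both C6 epimers)
Conditions: KO2CN=NCO2K (excess), AcOH (slow addition), CH2Cl2, −78 → 0 °C; repeated if needed
Reagents that add atoms: none
Why: Diimide reduction saturates the cis ring alkene by concerted hydrogen transfer without cleaving the O–O bond, and the internal alkyne, intrinsically slower than a cis-alkene and shielded by the silyl group, should be left.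

Step 11
Reactants: 17 methyl 2-[(3S)-6-methoxy-6-{5-[tri(propan-2-yl)silyl]pent-4-yn-1-yl}-1,2-dioxan-3-yl]acetate (epimer mixture)
Product: 18 methyl 2-[(3S,6R)-6-methoxy-6-{5-[tri(propan-2-yl)silyl]pent-4-yn-1-yl}-1,2-dioxan-3-yl]acetate
Conditions: TsOH·H2O (10 mol%), MeOH, rt; chromatography, minor epimer resubmitted
Reagents that add atoms: methanol, CO
Why: Acid-catalysed ionisation of the peroxyketal in methanol equilibrates C6 alone, and the (3S,6R) isomer, with the methoxy group axial (anomeric effect) and both carbon substituents equatorial, should dominate.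

Step 12
Reactants: 18 methyl 2-[(3S,6R)-6-methoxy-6-{5-[tri(propan-2-yl)silyl]pent-4-yn-1-yl}-1,2-dioxan-3-yl]acetate
Product: 19 methyl 2-[(3S,6R)-6-methoxy-6-(pent-4-yn-1-yl)-1,2-dioxan-3-yl]acetate
Conditions: TBAF, AcOH (1:1), THF, 0 °C → rt
Reagents that add atoms: none
Why: Fluoride-induced protodesilylation of the alkynylsilane, with acetic acid buffering to suppress β-elimination of the peroxide from the ester and Kornblum–DeLaMare fragmentation.

Step 13
Reactants: 20 dec-9-yn-1-ol
Product: 22 (9E)-10-iododec-9-en-1-ol, via alkenylzirconocene alkoxide 21 (not isolated)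
Conditions: Cp2Zr(H)Cl (2.3 equiv), THF, 0 °C → rt; then I2, 0 °C
Reagents that add atoms: iodine, II
Why: Hydrozirconation with Schwartz reagent (one equivalent is consumed by the hydroxyl group) adds syn with zirconium at the terminal carbon, and iodinolysis with retention should give only the E-iodoalkene.

Step 14
Reactants: 22 (9E)-10-iododec-9-en-1-ol
Product: 23 (9E)-10-iododec-9-enal
Conditions: Dess–Martin periodinane, CH2Cl2, 0 °C → rt
Reagents that add atoms: none
Why: Dess–Martin oxidation converts the primary alcohol to the aldehyde under near-neutral conditions that leave the iodoalkene untouched.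

Step 15
Reactants: 19 methyl 2-[(3S,6R)-6-methoxy-6-(pent-4-yn-1-yl)-1,2-dioxan-3-yl]acetate; 23 (9E)-10-iododec-9-enal
Product: 24 methyl 2-[(3S,6R)-6-methoxy-6-[(6E)-15-oxopentadec-6-en-4-yn-1-yl]-1,2-dioxan-3-yl]acetate
Conditions: Pd(PPh3)4 (5 mol%), CuI (10 mol%), Et3N, THF, rt, degassed
Reagents that add atoms: none
Why: Sonogashira coupling of a terminal alkyne with an E-iodoalkene proceeds at room temperature with retention of geometry, conditions under which dialkyl peroxides and the spectator aldehyde should persist.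

Step 16
Reactants: 24 methyl 2-[(3S,6R)-6-methoxy-6-[(6E)-15-oxopentadec-6-en-4-yn-1-yl]-1,2-dioxan-3-yl]acetate
Product: 25 methyl 2-[(3S,6R)-6-[(6E)-hexadec-6-ene-4,15-diyn-1-yl]-6-methoxy-1,2-dioxan-3-yl]acetate (CNP0314169.1)
Conditions: dimethyl (1-diazo-2-oxopropyl)phosphonate, K2CO3, MeOH, 0 °C → rt
Reagents that add atoms: dimethyl (1-diazo-2-oxopropyl)phosphonate, COP(=O)(OC)C(=[N+]=[N-])C(C)=O
Why: Ohira–Bestmann (Seyferth–Gilbert) homologation turns the aldehyde into the terminal alkyne through the alkylidene carbene under mild carbonate conditions that the β-peroxy ester and the peroxyketal should tolerate at low temperature.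

**Compound list**

1 | 2,3-dimethylbut-2-ene | CC(C)=C(C)C | starting material
2 | 2-hydroperoxy-2-methoxypropane | COC(C)(C)OO | intermediate
3 | (2E,4E)-hexa-2,4-dienal | C/C=C/C=C/C=O | starting material
4 | (3R,4E)-3-[(2-methoxypropan-2-yl)peroxy]hex-4-enal | C/C=C/[C@@H](CC=O)OOC(C)(C)OC | intermediate
5 | (3R,4E)-3-[(2-methoxypropan-2-yl)peroxy]hex-4-enoic acid | C/C=C/[C@@H](CC(=O)O)OOC(C)(C)OC | intermediate
6 | methyl (3R,4E)-3-[(2-methoxypropan-2-yl)peroxy]hex-4-enoate | C/C=C/[C@@H](CC(=O)OC)OOC(C)(C)OC | intermediate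
7 | methyl (3R,4E)-3-hydroperoxyhex-4-enoate | C/C=C/[C@@H](CC(=O)OC)OO | intermediate
8 | 5-chloropent-1-yne | C#CCCCCl | starting material
9 | (5-chloropent-1-yn-1-yl)lithium | [Li]C#CCCCCl | intermediate
10 | (5-chloropent-1-yn-1-yl)tri(propan-2-yl)silane | ClCCCC#C[Si](C(C)C)(C(C)C)C(C)C | intermediate
11 | (5-iodopent-1-yn-1-yl)tri(propan-2-yl)silane | ICCCC#C[Si](C(C)C)(C(C)C)C(C)C | intermediate
12 | methoxyallene (1-methoxypropa-1,2-diene) | COC=C=C | starting material
13 | (1-methoxypropa-1,2-dien-1-yl)lithium | [Li]C(OC)=C=C | intermediate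
14 | (6-methoxyocta-6,7-dien-1-yn-1-yl)tri(propan-2-yl)silane | C=C=C(OC)CCCC#C[Si](C(C)C)(C(C)C)C(C)C | intermediate
15 | methyl (3R,4E)-3-({3-methoxy-8-[tri(propan-2-yl)silyl]oct-1-en-7-yn-3-yl}peroxy)hex-4-enoate (both ketal epimers) | C/C=C/[C@@H](CC(=O)OC)OOC(OC)(C=C)CCCC#C[Si](C(C)C)(C(C)C)C(C)C | intermediate
16 | methyl 2-[(3R)-6-methoxy-6-{5-[tri(propan-2-yl)silyl]pent-4-yn-1-yl}-3,6-dihydro-1,2-dioxin-3-yl]acetate (both C6 epimers) | CC(C)[Si](C(C)C)(C(C)C)C#CCCCC1(OC)C=C[C@@H](CC(=O)OC)OO1 | intermediate
17 | methyl 2-[(3S)-6-methoxy-6-{5-[tri(propan-2-yl)silyl]pent-4-yn-1-yl}-1,2-dioxan-3-yl]acetate (both C6 epimers) | CC(C)[Si](C(C)C)(C(C)C)C#CCCCC1(OC)CC[C@@H](CC(=O)OC)OO1 | intermediate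
18 | methyl 2-[(3S,6R)-6-methoxy-6-{5-[tri(propan-2-yl)silyl]pent-4-yn-1-yl}-1,2-dioxan-3-yl]acetate | CC(C)[Si](C(C)C)(C(C)C)C#CCCC[C@]1(OC)CC[C@@H](CC(=O)OC)OO1 | intermediate
19 | methyl 2-[(3S,6R)-6-methoxy-6-(pent-4-yn-1-yl)-1,2-dioxan-3-yl]acetate | C#CCCC[C@]1(OC)CC[C@@H](CC(=O)OC)OO1 | intermediate
20 | dec-9-yn-1-ol | C#CCCCCCCCCO | starting material
21 | chlorido{[(9E)-10-(chloridozirconocenyl)dec-9-en-1-yl]oxy}zirconocene | Cl[Zr](OCCCCCCCC/C=C/[Zr](Cl)(C1C=CC=C1)C1C=CC=C1)(C1C=CC=C1)C1C=CC=C1 | intermediate
22 | (9E)-10-iododec-9-en-1-ol | OCCCCCCCC/C=C/I | intermediate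
23 | (9E)-10-iododec-9-enal | O=CCCCCCCC/C=C/I | intermediate
24 | methyl 2-[(3S,6R)-6-methoxy-6-[(6E)-15-oxopentadec-6-en-4-yn-1-yl]-1,2-dioxan-3-yl]acetate | O=CCCCCCCC/C=C/C#CCCC[C@]1(OC)CC[C@@H](CC(=O)OC)OO1 | intermediate
25 | methyl 2-[(3S,6R)-6-[(6E)-hexadec-6-ene-4,15-diyn-1-yl]-6-methoxy-1,2-dioxan-3-yl]acetate | C#CCCCCCCC/C=C/C#CCCC[C@]1(OC)CC[C@@H](CC(=O)OC)OO1 | target

**Step count**

Total: 16 steps. Longest linear sequence: 11 steps (steps 1–4, 8–12, 15, 16).

**Steps most likely to fail**

Step 2. The peroxide addition may show poor facial selectivity, or the adduct may lose enantiopurity through reversible addition under the amine, so that 7 arrives with too low an enantiomeric excess. The fallback is a resolution through diastereomeric peroxyketals; it sets out from 7 of insufficient purity and returns to 7. Commercial (1S,2R)-2-phenylcyclohexan-1-ol is acetylated (Ac2O, pyridine) to (1S,2R)-2-phenylcyclohexyl acetate F1, and Tebbe methylenation gives (1S,2R)-2-phenylcyclohexyl prop-1-en-2-yl ether F2. PPTS-catalysed addition of scalemic 7 to this enol ether should give methyl (3R,4E)-3-[(2-{[(1S,2R)-2-phenylcyclohexyl]oxy}propan-2-yl)peroxy]hex-4-enoate F3 together with its 3S diastereomer F4, to be separated by chromatography. Aqueous acetic acid in THF then releases enantiopure 7 from the 3R diastereomer.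

Step 8. Protonation of the allene may outrun capture by the hydroperoxide, leading to hydrolysis or oligomerisation of 14 and to acid-induced loss of the allylic hydroperoxide. The fallback replaces kinetic addition by equilibrium exchange on a stable, purifiable ketal; it sets out from 14 and returns at 15. Methanol is added to 14 (PPTS, MeOH, 0 °C) to give (6,6-dimethoxyoct-7-en-1-yn-1-yl)tri(propan-2-yl)silane F5. An excess of this ketal is then exchanged with 7 (PPTS, CH2Cl2, 5 Å sieves to take up methanol) to give 15.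

Step 9. Ring closure may stall because both alkenes sit next to oxygenated, branched carbons, and prolonged heating with ruthenium may then cleave the O–O bond or isomerise the alkenes. The fallback forms C4–C5 by cross-metathesis with an unhindered enone and closes the ring by peroxyketalisation instead; it sets out from 6 (isolated by omitting the PPTS stage of step 4) and 14 and returns at 18. Mild aqueous acid (oxalic acid, wet THF) hydrolyses 14 to 8-[tri(propan-2-yl)silyl]oct-1-en-7-yn-3-one F6. Cross-metathesis of 6 with this enone (Hoveyda–Grubbs II, CH2Cl2, 40 °C) should give methyl (3R,4E)-3-[(2-methoxypropan-2-yl)peroxy]-6-oxo-11-[tri(propan-2-yl)silyl]undec-4-en-10-ynoate F7. Acid-buffered diimide reduces the enone alkene to methyl (3S)-3-[(2-methoxypropan-2-yl)peroxy]-6-oxo-11-[tri(propan-2-yl)silyl]undec-10-ynoate F8. TsOH in methanol then unmasks the hydroperoxide, which closes onto the ketone and equilibrates to 18.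

**Further compounds**

F1 | step 2 | (1S,2R)-2-phenylcyclohexyl acetate | CC(=O)O[C@H]1CCCC[C@@H]1c1ccccc1
F2 | step 2 | (1S,2R)-2-phenylcyclohexyl prop-1-en-2-yl ether | CC(=C)O[C@H]1CCCC[C@@H]1c1ccccc1
F3 | step 2 | methyl (3R,4E)-3-[(2-{[(1S,2R)-2-phenylcyclohexyl]oxy}propan-2-yl)peroxy]hex-4-enoate | C/C=C/[C@@H](CC(=O)OC)OOC(C)(C)O[C@H]1CCCC[C@@H]1c1ccccc1
F4 | step 2 | methyl (3S,4E)-3-[(2-{[(1S,2R)-2-phenylcyclohexyl]oxy}propan-2-yl)peroxy]hex-4-enoate | C/C=C/[C@H](CC(=O)OC)OOC(C)(C)O[C@H]1CCCC[C@@H]1c1ccccc1
F5 | step 8 | (6,6-dimethoxyoct-7-en-1-yn-1-yl)tri(propan-2-yl)silane | COC(OC)(C=C)CCCC#C[Si](C(C)C)(C(C)C)C(C)C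
F6 | step 9 | 8-[tri(propan-2-yl)silyl]oct-1-en-7-yn-3-one | C=CC(=O)CCCC#C[Si](C(C)C)(C(C)C)C(C)C
F7 | step 9 | methyl (3R,4E)-3-[(2-methoxypropan-2-yl)peroxy]-6-oxo-11-[tri(propan-2-yl)silyl]undec-4-en-10-ynoate | COC(=O)C[C@H](/C=C/C(=O)CCCC#C[Si](C(C)C)(C(C)C)C(C)C)OOC(C)(C)OC
F8 | step 9 | methyl (3S)-3-[(2-methoxypropan-2-yl)peroxy]-6-oxo-11-[tri(propan-2-yl)silyl]undec-10-ynoate | COC(=O)C[C@H](CCC(=O)CCCC#C[Si](C(C)C)(C(C)C)C(C)C)OOC(C)(C)OC
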